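(The data are simulated with constants of no real substance, and the scatter is random.)

The question is which way of adding the reagents leaves the most target after 1.5 h.

| flask | substrate | fresh partner | coupling partner | capture agent | remark | time |
|---|---|---|---|---|---|---|
| Saturday's | 0.080 M | 1 equiv | 2 equiv | 8 mM | run made earlier |  |
| Tuesday's | 0.080 M | 1 equiv | 1.3 equiv | 8 mM | run made earlier |  |
| Sunday's | 0.080 M | 1 equiv | 3 equiv | 8 mM | run made earlier |  |
| Thursday's | 0.080 M | 0.50 equiv | 2 equiv | 8 mM | run made earlier |  |
| alpha | 0.080 M | 1.00 equiv (fed, over 50 min) | 2.00 equiv | 8.00 mM | all else is in the flask from the start; the feed brings no volume worth counting | 1.5 h |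
| eta | 0.080 M (fed, over 50 min) | 1.00 equiv | 2.00 equiv | 8.00 mM | all else is in the flask from the start; the feed brings no volume worth counting | 1.5 h |
| gamma | 0.080 M (fed, over 12 min) | 1.00 equiv | 2.00 equiv | 8.00 mM | all else is in the flask from the start; the feed brings no volume worth counting | 1.5 h |
| epsilon | 0.080 M | 1.00 equiv | 2.00 equiv | 8.00 mM | everything together at the start | 1.5 h |

- which flask leads in amount of target, in percent of the substrate charged ("all alike" within 1.5 percentage points) (alpha / eta / gamma / epsilon / all alike)
- how much target is there at the end, in percent of the substrate charged: alpha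
- how much target is there at the end, in percent of the substrate charged: eta
- how much target is there at the end, in percent of the substrate charged: gamma
- how much target is there at the end, in percent of the substrate charged: epsilon



| run | time / min | target / % |
|---|---|---|
| Saturday's | 8.00 | 13.9 |
| Saturday's | 12.0 | 18.2 |
| Saturday's | 15.0 | 18.6 |
| Saturday's | 25.0 | 23.9 |
| Saturday's | 40.0 | 28.4 |
| Saturday's | 60.0 | 29.9 |
| Saturday's | 90.0 | 32.8 |
| Tuesday's | 12.0 | 9.4 |
| Tuesday's | 25.0 | 11.6 |
| Tuesday's | 40.0 | 12.2 |
| Tuesday's | 50.0 | 11.8 |
| Tuesday's | 60.0 | 13.0 |
| Tuesday's | 80.0 | 14.0 |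
| Tuesday's | 90.0 | 14.5 |
| Sunday's | 8.00 | 22.1 |
| Sunday's | 12.0 | 25.7 |
| Sunday's | 15.0 | 28.6 |
| Sunday's | 25.0 | 33.3 |
| Sunday's | 40.0 | 38.1 |
| Sunday's | 60.0 | 39.3 |
| Sunday's | 90.0 | 38.0 |
| Thursday's | 8.00 | 7.0 |
| Thursday's | 15.0 | 11.6 |
| Thursday's | 25.0 | 13.2 |
| Thursday's | 50.0 | 18.8 |
| Thursday's | 90.0 | 20.1 |

(each reading ± 1 percentage point)

Down the last rows, the target reads 14.5% with 1.3 equiv of coupling partner, 32.8% with 2 equiv and 38.0% with 3 equiv, so the second rise in the charge gains less than the first. Across the first rows, Thursday's reading is half of Saturday's, which has twice the fresh partner, so within the scatter the early rate in these two runs follows c(fresh partner). At the end, Thursday's flask has 20.1% against Saturday's 32.8%. That pair gives a slope.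

A steady feed has delivered, averaged over the run, one minus half the ratio of feed time to run time of its charge. Dividing the time-mean delivered fresh partner by the time-mean delivered substrate, both per substrate charged, gives the lead 1.38 for eta. Alpha has 0.722, gamma 1.07, Saturday's recipe and epsilon one, and Thursday's flask 0.500.

Thursday's and Saturday's readings give 25 percentage points per unit of lead. This reckoning assumes that a substrate feed raises the lead as a smaller substrate charge would, though no earlier run varied the substrate. It gives alpha 25.7%, gamma 34.6% and eta 42.6%, with epsilon at Saturday's reading, so eta comes first. The lead of eta stands furthest above the lead of one that Saturday's run reached, so the eta figure is the least secure of these reckoned ones.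

The forecast differs: it names alpha as the leader, gives alpha 36%, eta 21%, gamma 29% and epsilon 33%, and says of the two substrate feeds: “Feeding substrate lets the partner decay before substrate arrives”.

The flasks give eta 38.6%, gamma 34.6%, epsilon 32.7% and alpha 26.1%.

    target ⇌ isomer of the product (K = 1.00, k = 0.00250 s⁻¹)
    open intermediate → side product (k = 2.30 × 10⁻⁴ s⁻¹)
    substrate + coupling partner → open intermediate (k = 0.100 M⁻¹ s⁻¹)
    open intermediate + second intermediate → target (k = 0.0760 M⁻¹ s⁻¹)
    coupling partner + fresh partner → second intermediate (k = 0.0100 M⁻¹ s⁻¹)
    second intermediate + capture agent → trapped intermediate (k = 0.0730 M⁻¹ s⁻¹)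

Each target takes one open intermediate and one second intermediate. At 1.50 h in eta, the substrate step uses coupling partner at 0.85 of the rate of the fresh partner step. Side product stands at 14.7% in eta and 45.8% in alpha. Eta's lead of 1.38 reckoned 42.6%, which is 4 points above the flask, and eta ends with 5.14% of its coupling partner. A neighbour with the same lead and 5.00 equiv of coupling partner gives 42.7%, with 60.0% of that charge left.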